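**Assumption:** hypothamnolic acid has no stereocentre or other stereogenic element (it is achiral), so "single enantiomer" means the compound as drawn and no stereocontrol is needed.

## Retrosynthetic overview

1. The target comes from protected depside 14 by one global acidolysis (two tert-butyl esters and one O-Boc).
2. Key disconnection: the aryl C5–O bond of the depside ester, not the acyl C–O bond. It is made by a copper-mediated radical C–H aroyloxylation of ring-B phenol 13 with ring-A tert-butyl perester 8.
3. Ring A is never constructed. The arene of m-cresol is decorated by O-methylation, Ir C–H borylation/oxidation, O-Boc/anionic Fries, Mg-directed ortho-formylation, and radical peresterification of the aldehyde.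
4. Ring B is the only ring built: Michael–Dieckmann annulation of tert-butyl acetoacetate with methyl crotonate (C-methylated in the same pot), then dehydrogenative aromatisation.
5. Order: ring B carbocycle formed (step 9), aromatised (step 10), then the two arenes are joined (step 11) and deprotected (step 12).

## Ring A fragment

**Step 1**
Reactants: 1, m-cresol (3-methylphenol)
Product: 2, 3-methylanisole
Conditions: MeI, K2CO3, acetone, reflux
Reagents that add atoms: iodomethane, CI
Why: Williamson O-methylation of the phenoxide (SN2).

**Step 2**
Reactants: 2, 3-methylanisole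
Product: 3, 3-methoxy-5-methylphenol
Conditions: [Ir(OMe)(cod)]2 (1 mol %), dtbpy, B2pin2, hexane, 80 °C; then Oxone, acetone/H2O, rt (one pot)
Reagents that add atoms: Oxone (potassium peroxymonosulfate, supplies the phenolic O), [K+].[O-]S(=O)(=O)OO
Why: Sterically controlled Ir-catalysed aromatic C–H borylation takes the only C–H meta to both substituents (C5), and the aryl boronate is oxidised in situ to the phenol (borylation/oxidation sequence).

**Step 3**
Reactants: 3, 3-methoxy-5-methylphenol
Product: 4, tert-butyl (3-methoxy-5-methylphenyl) carbonate
Conditions: Boc2O, DMAP (cat.), MeCN, rt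
Reagents that add atoms: di-tert-butyl dicarbonate, CC(C)(C)OC(=O)OC(=O)OC(C)(C)C
Why: DMAP-catalysed O-acylation of the phenol; this installs the group that becomes the ring-A carboxyl.

**Step 4**
Reactants: 4, tert-butyl (3-methoxy-5-methylphenyl) carbonate
Product: 5, tert-butyl 2-hydroxy-6-methoxy-4-methylbenzoate
Conditions: LDA (1.5 equiv), THF, −78 → 0 °C; aq. NH4Cl
Reagents that add atoms: none
Why: Anionic ortho-Fries rearrangement: LDA lithiates the position flanked by OBoc and OMe (cooperative directed ortho-metalation), and the aryllithium takes its own carbonate by a 1,3 O→C shift, placing CO2tBu between the two oxygens and freeing the phenol.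

**Step 5**
Reactants: 5, tert-butyl 2-hydroxy-6-methoxy-4-methylbenzoate
Product: 6, tert-butyl 3-formyl-2-hydroxy-6-methoxy-4-methylbenzoate
Conditions: MgCl2, Et3N, (CH2O)n, MeCN, reflux
Reagents that add atoms: paraformaldehyde (formaldehyde), C=O
Why: Mg-phenoxide-directed ortho-formylation (Casnati–Skattebøl) is strictly ortho to OH, and the only free ortho position is the one between OH and CH3 (para to OMe), so the regiochemistry is unambiguous.

**Step 6**
Reactants: 6, tert-butyl 3-formyl-2-hydroxy-6-methoxy-4-methylbenzoate
Product: 7, tert-butyl 2-[(tert-butoxycarbonyl)oxy]-3-formyl-6-methoxy-4-methylbenzoate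
Conditions: Boc2O, DMAP, Et3N, CH2Cl2, rt → 40 °C
Reagents that add atoms: di-tert-butyl dicarbonate, CC(C)(C)OC(=O)OC(=O)OC(C)(C)C
Why: DMAP-catalysed Boc protection masks the ring-A phenol so that no O–H on this fragment is exposed to alkoxyl radicals in steps 7 and 11; it is acid-labile like the ester.

**Step 7**
Reactants: 7, the O-Boc aldehyde
Product: 8, tert-butyl 2-[(tert-butoxycarbonyl)oxy]-3-[(tert-butylperoxy)carbonyl]-6-methoxy-4-methylbenzoate (the tert-butyl perester of the carboxyl flanked by OBoc and CH3)
Conditions: t-BuOOH (70 % aq., 4 equiv), Bu4NI (20 mol %), EtOAc, 40–60 °C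
Reagents that add atoms: tert-butyl hydroperoxide, CC(C)(C)OO
Why: Iodide/TBHP radical oxidative peresterification of an aldehyde: t-BuO•/t-BuOO• abstract the formyl hydrogen and the aroyl radical recombines with t-BuOO•, giving the perester directly; OBoc and the tert-butyl ester are inert under these neutral conditions.

## Ring B fragment

**Step 8**
Reactants: 9, diketene (4-methylideneoxetan-2-one)
Product: 10, tert-butyl acetoacetate
Conditions: t-BuOH, NaOAc (cat.), 80–110 °C
Reagents that add atoms: tert-butanol, CC(C)(C)O
Why: Nucleophilic ring-opening of diketene by the alcohol (acetoacetylation).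

**Step 9**
Reactants: 10, tert-butyl acetoacetate; 11, methyl (E)-but-2-enoate (methyl crotonate)
Product: 12, tert-butyl 3,6-dimethyl-2,4-dioxocyclohexane-1-carboxylate (racemic mixture of diastereomers and enol tautomers)
Conditions: t-BuOK (1.05 equiv), t-BuOH, reflux; then MeI (1.2 equiv), 40 °C; brief dilute-acid work-up
Reagents that add atoms: iodomethane, CI
Why: Michael addition of the β-keto ester enolate to the crotonate and Dieckmann closure give the cyclohexane-1,3-dione enolate, which is C-methylated in situ between the two carbonyls; the tert-butyl ester resists transesterification, and the stereocentres formed are erased in step 10.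

**Step 10**
Reactants: 12, the dione
Product: 13, tert-butyl 2,4-dihydroxy-3,6-dimethylbenzoate
Conditions: DDQ (1.1 equiv), 1,4-dioxane, 80 °C
Reagents that add atoms: none
Why: DDQ dehydrogenation (hydride abstraction from the enol, proton loss) followed by tautomerisation of the dione to the resorcinol, driven by aromatisation and run without acid so the tert-butyl ester survives.

## Union and deprotection

**Step 11 (key step)**
Reactants: 8, the ring-A tert-butyl perester; 13, tert-butyl 2,4-dihydroxy-3,6-dimethylbenzoate (2 equiv, excess recovered)
Product: 14, tert-butyl 5-({2-[(tert-butoxycarbonyl)oxy]-3-(tert-butoxycarbonyl)-4-methoxy-6-methylbenzoyl}oxy)-2,4-dihydroxy-3,6-dimethylbenzoate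
Conditions: Cu(MeCN)4PF6 (10 mol %), PhCF3, 50 °C, Ar, slow addition of 8
Reagents that add atoms: none
Why: Proposed new method: a Kharasch–Sosnovsky-type radical relay in which Cu(I) cleaves the perester O–O bond to a Cu(II) aroate and t-BuO•, t-BuO• abstracts the free (non-chelated) 4-OH hydrogen of 13 to give a phenoxyl (oxa-allyl) radical with spin at C5, the only unsubstituted ring carbon, and this radical is captured by the Cu(II) aroate with C–O reductive elimination and tautomerisation to the catechol mono-ester, regenerating Cu(I). The ring-A acid stays on copper and is never a free aroyloxyl radical, so decarboxylation and abstraction from its ortho methyl are avoided. The closest known reactions are Kharasch–Sosnovsky allylic acyloxylation with tert-butyl perbenzoate/Cu, and the ortho-benzoyloxylation of phenols by diaroyl peroxides.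

**Step 12**
Reactants: 14, the protected depside
Product: 15, hypothamnolic acid
Conditions: TFA/CH2Cl2 (1:1), Et3SiH, 0 °C → rt
Reagents that add atoms: none
Why: Acidolysis (loss of tert-butyl cation, scavenged by the silane) removes both tert-butyl esters and the O-Boc carbonate in one operation; the hindered aryl ester and the aryl methyl ether are stable to TFA, and keeping the reaction cold and short limits decarboxylation of the ring-B acid.

## Compound list

1 | m-cresol | Cc1cccc(O)c1 | starting material
2 | 3-methylanisole | COc1cccc(C)c1 | intermediate
3 | 3-methoxy-5-methylphenol | COc1cc(C)cc(O)c1 | intermediate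
4 | tert-butyl (3-methoxy-5-methylphenyl) carbonate | COc1cc(C)cc(OC(=O)OC(C)(C)C)c1 | intermediate
5 | tert-butyl 2-hydroxy-6-methoxy-4-methylbenzoate | COc1cc(C)cc(O)c1C(=O)OC(C)(C)C | intermediate
6 | tert-butyl 3-formyl-2-hydroxy-6-methoxy-4-methylbenzoate | COc1cc(C)c(C=O)c(O)c1C(=O)OC(C)(C)C | intermediate
7 | tert-butyl 2-[(tert-butoxycarbonyl)oxy]-3-formyl-6-methoxy-4-methylbenzoate | COc1cc(C)c(C=O)c(OC(=O)OC(C)(C)C)c1C(=O)OC(C)(C)C | intermediate
8 | tert-butyl 2-[(tert-butoxycarbonyl)oxy]-3-[(tert-butylperoxy)carbonyl]-6-methoxy-4-methylbenzoate | COc1cc(C)c(C(=O)OOC(C)(C)C)c(OC(=O)OC(C)(C)C)c1C(=O)OC(C)(C)C | intermediate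
9 | diketene | C=C1CC(=O)O1 | starting material
10 | tert-butyl acetoacetate | CC(=O)CC(=O)OC(C)(C)C | intermediate
11 | methyl (E)-but-2-enoate | C/C=C/C(=O)OC | starting material
12 | tert-butyl 3,6-dimethyl-2,4-dioxocyclohexane-1-carboxylate (stereoisomer/tautomer mixture) | CC1CC(=O)C(C)C(=O)C1C(=O)OC(C)(C)C | intermediate
13 | tert-butyl 2,4-dihydroxy-3,6-dimethylbenzoate | Cc1cc(O)c(C)c(O)c1C(=O)OC(C)(C)C | intermediate
14 | tert-butyl 5-({2-[(tert-butoxycarbonyl)oxy]-3-(tert-butoxycarbonyl)-4-methoxy-6-methylbenzoyl}oxy)-2,4-dihydroxy-3,6-dimethylbenzoate | COc1cc(C)c(C(=O)Oc2c(C)c(C(=O)OC(C)(C)C)c(O)c(C)c2O)c(OC(=O)OC(C)(C)C)c1C(=O)OC(C)(C)C | intermediate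
15 | hypothamnolic acid | COc1cc(C)c(C(=O)Oc2c(C)c(C(=O)O)c(O)c(C)c2O)c(O)c1C(=O)O | target

## Step count

Total steps: 12. Longest linear sequence: 9 (steps 1–7, 11, 12); the ring-B branch is 3 steps (8–10).

## Steps most likely to fail, with fallbacks

1. **Step 11 (radical C–H aroyloxylation).** Risks are over-oxidation of the electron-rich phenol by Cu/peroxide, attack at the methyl-bearing C3, and slow transfer of the hindered aroate. Fallback: oxidise aldehyde 7 to the acid, make the symmetrical diaroyl peroxide, and react it with 13 without copper, using the classical ortho-aroyloxylation of phenols by diaroyl peroxides (caged phenoxyl/aroyloxyl radical pair). This changes both the radical precursor and the bond-forming mechanism.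
2. **Step 10 (DDQ aromatisation of a tert-butyl β-keto ester dione).** Risks are over-oxidation of the resorcinol product and thermal loss of the ester. Fallback: build ring B as the methyl ester (methyl acetoacetate in step 9), aromatise by the robust halogenation–dehydrohalogenation sequence, cleave the methyl ester with BCl3, and re-esterify the acid with N,N-dimethylformamide di-tert-butyl acetal.
3. **Step 7 (direct peresterification of a 2,6-disubstituted aldehyde).** Risks are slow reaction and ring iodination. Fallback: a two-step ionic route, Pinnick oxidation of 7 to the carboxylic acid, then the acid chloride under neutral conditions (1-chloro-N,N,2-trimethylpropenylamine) and acylation of t-BuOOH with pyridine.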